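**Feed time.** A day per whole charge is the unit of the feed time, the quantity reckoned here. The feed time is the time of the first reading divided by the fraction of the charge then present as target: the time for the whole charge at the opening rate.

| flask | substrate | free catalyst | remark | time |
|---|---|---|---|---|
| south | 0.70 M | 1 mol% | run made earlier |  |
| north-east | 1.1 M | 1 mol% | run made earlier |  |
| east | 0.50 M | 2 mol% | run made earlier |  |
| flask | 0.50 M | 1 mol% |  | 6.0 d |

| run | time / d | target / % |
|---|---|---|
| south | 0.0833 | 28.7 |
| south | 0.208 | 57.4 |
| south | 0.417 | 68.3 |
| south | 1.04 | 61.4 |
| south | 2.00 | 62.7 |
| south | 5.00 | 61.0 |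
| north-east | 0.0833 | 27.6 |
| north-east | 0.208 | 56.9 |
| north-east | 0.417 | 68.0 |
| north-east | 1.04 | 64.4 |
| north-east | 2.00 | 61.0 |
| north-east | 5.00 | 61.8 |
| east | 0.0833 | 46.1 |
| east | 0.250 | 71.6 |
| east | 0.625 | 61.2 |
| east | 1.67 | 60.8 |
| east | 5.00 | 61.5 |

(each reading ± 1 percentage point)

1. the best time, 6.0 d at the latest, for target
2. the amount of target, in percent of the substrate charged, at that time
3. earliest time at which at least nineteen twentieths of that best amount are there, in d
4. latest time at which they still are, in d

- the earlier runs were read with a standard deviation of 1 percentage point

**Fast rung.** The east run, at 2 mol%, has a feed time of 0.181 d. It reads 71.6% at 0.250 d, and target then falls.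

**Middle rung.** The south and north-east runs, both at 1 mol%, open at 28.7% and 27.6%, about one scatter apart despite their different substrate charges. The flask is taken onto that curve, although its charge lies below both. The south reading then gives the flask a feed time of 0.290 d, longer than in the east run.

**Slow rung.** The 6.0 d allowed are far longer than the feed time, so the flask should end on the plateau, read from the last points of the runs as 61.4%. That plateau reads as thermodynamic control, and the peak before it as kinetic control.

**The crossing.** Control changes hands where the feed of target falls to its loss, which I expect just past the feed time. The east reading of 71.6% stands 10 points above the plateau. Taking this excess as inversely proportional to feed time, my own reckoning puts the peak of the flask 6.3 points above the plateau, at 67.8%.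

**Forecast.** The forecast gives 72% at 0.52 d, with a window from 0.42 d to 0.72 d. Its ground: “Time therefore scales with mol%”. My peak is lower than that.

**Result.** The flask reaches 67.3% at 0.356 d, and the window runs from 0.270 d to 0.531 d.

    catalyst intermediate B → free catalyst + target (k = 55.0 h⁻¹)
    catalyst intermediate A ⇌ catalyst intermediate B (K = 1.00, k = 1300 h⁻¹)
    substrate + free catalyst → catalyst intermediate A (k = 150 L mol⁻¹ h⁻¹)
    2 catalyst intermediate B ⇌ resting dimer, settled at all times (K = 200 L mol⁻¹)
    target ⇌ isomer of the product (K = 0.630, k = 0.130 h⁻¹)

**Neighbour.** At its best time the flask holds 4.30% of substrate and 28.2% of isomer of the product, and that time is 1.23 feed times. Scaled inversely with loading from the feed time of the flask, the feed time of the neighbour flask at 0.25 mol% comes to 1.16 d, for which the excess rule gives 1.6 points above the plateau. That neighbour's best is 61.3%, and its end stands at 61.3%.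

The earlier runs and the new flask were generated by integration with constants of no real substance; scatter was added.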